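**Plan**

1. Retrosynthesis: the syringoyl ester is cut at C3–O and C3 is taken back to a ketone. C4 is then excised by cutting C3–C4 and C4–C4a, which contracts ring C to a 2-arylbenzofuran-3(2H)-one. That ring opens at the acyl–arene bond C3–C3a and at the aryl ether bond O1–C2.
2. Enabling feature: C4 is the only ring-C carbon with neither oxygen nor aryl on it, a bare CH2 between carbinol carbon C3 and A-ring carbon C4a. C4a lies ortho, ortho and para to the oxygens on C5, C8a (O1) and C7, so it is an excellent migrating aryl carbon.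
3. Forward order: the B-ring diazoester and the A-ring phenol are joined at O1–C2, the five-membered furanone closes by acylation, and one-carbon insertion enlarges it to the six-membered pyranone. Reduction, esterification and debenzylation follow.
4. Stereochemistry: C2 of the flavan-3-one is enolisable, so one Ru-catalysed hydrogenation under dynamic kinetic resolution sets C2 (R) and C3 (R) together. The cis relation comes from hydride approach anti to the 2-aryl group and the absolute sense from the ligand; no later step breaks a bond at either centre.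

Key step: step 6

Assumption: the sense of induction of the (S)-BINAP/(R,R)-DPEN ruthenium catalyst in step 7 is carried over from 2-substituted cyclohexanones; should a pilot run show the opposite sense, the mirror-image catalyst is used. Compounds 7–10, 12 and 13 are racemic at C2.

**Step 1**
Reactants: 1 3,4-dihydroxyphenylacetic acid; 2 benzyl bromide
Product: 3 benzyl 2-[3,4-bis(benzyloxy)phenyl]acetate
Conditions: BnBr (3.3 equiv), K2CO3, DMF, 60 °C, Ar
Reagents that add atoms: benzyl bromide (2), BrCc1ccccc1
Why: Williamson etherification of both catechol hydroxyls together with O-alkylation of the carboxylate under carbonate base should give the tribenzyl compound in one operation, the base being too weak to benzylate the benzylic carbon.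

**Step 2**
Reactants: 3 benzyl 2-[3,4-bis(benzyloxy)phenyl]acetate; 4 4-acetamidobenzenesulfonyl azide (p-ABSA)
Product: 5 benzyl 2-[3,4-bis(benzyloxy)phenyl]-2-diazoacetate
Conditions: p-ABSA, DBU, MeCN, 0 °C → rt
Reagents that add atoms: 4-acetamidobenzenesulfonyl azide (4), CC(=O)Nc1ccc(cc1)S(=O)(=O)N=[N+]=[N-]
Why: Regitz diazo transfer, in which DBU deprotonates the arylacetate α-carbon and the enolate takes N2 from the sulfonyl azide, is a standard preparation of aryldiazoacetates that leaves benzyl ethers and the benzyl ester untouched.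

**Step 3**
Reactants: 5 benzyl 2-[3,4-bis(benzyloxy)phenyl]-2-diazoacetate; 6 3,5-bis(benzyloxy)phenol
Product: 7 racemic benzyl 2-[3,5-bis(benzyloxy)phenoxy]-2-[3,4-bis(benzyloxy)phenyl]acetate
Conditions: Rh2(OAc)4 (1 mol%), CH2Cl2, rt, slow addition of 5
Reagents that add atoms: none
Why: Rhodium carbenoid O–H insertion, in which the phenol oxygen captures the donor/acceptor carbenoid as an oxonium ylide that shifts a proton, should form the O1–C2 aryl ether bond faster than attack on the arene; the new centre (future C2) forms racemic, which is harmless because it is equilibrated in step 7.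

**Step 4**
Reactants: 7 racemic benzyl 2-[3,5-bis(benzyloxy)phenoxy]-2-[3,4-bis(benzyloxy)phenyl]acetate
Product: 8 racemic 2-[3,5-bis(benzyloxy)phenoxy]-2-[3,4-bis(benzyloxy)phenyl]acetic acid
Conditions: LiOH·H2O, THF/MeOH/H2O, rt; then 1 M HCl
Reagents that add atoms: lithium hydroxide, [Li+].[OH-]
Why: Saponification of the activated α-aryloxy ester by hydroxide (acyl substitution) should proceed at room temperature without touching the aryl benzyl ethers.

**Step 5**
Reactants: 8 racemic 2-[3,5-bis(benzyloxy)phenoxy]-2-[3,4-bis(benzyloxy)phenyl]acetic acid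
Product: 10 racemic 4,6-bis(benzyloxy)-2-[3,4-bis(benzyloxy)phenyl]benzofuran-3(2H)-one, via mixed trifluoroacetic anhydride 9 (not isolated)
Conditions: (CF3CO)2O (1.5 equiv), CH2Cl2, 0 °C, Ar; cold pH 7 buffer work-up, product used promptly
Reagents that add atoms: none
Why: Intramolecular Friedel–Crafts acylation through the mixed trifluoroacetic anhydride should close the five-membered furanone, because the attacked ring carbon is ortho to the ether oxygen and ortho and para to the two benzyloxy groups (and equivalent to its twin by symmetry), under acid mild enough for benzyl ethers.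

**Step 6**
Reactants: 10 racemic 4,6-bis(benzyloxy)-2-[3,4-bis(benzyloxy)phenyl]benzofuran-3(2H)-one; 11 trimethylsilyldiazomethane
Product: 13 racemic 5,7-bis(benzyloxy)-2-[3,4-bis(benzyloxy)phenyl]chroman-3-one, via 4-trimethylsilyl ketone 12 (not isolated)
Conditions: TMSCHN2 (2 equiv), Sc(OTf)3 (20 mol%), CH2Cl2, −78 → 0 °C, Ar; then 1 M HCl, THF, 0 °C
Reagents that add atoms: trimethylsilyldiazomethane (11), C[Si](C)(C)C=[N+]=[N-]
Why: Proposed new method: the nucleophilic diazo carbon adds to the Sc(III)-bound, ring-strained C3 carbonyl (forming C3–C4), and in the resulting diazonium alkoxide the aryl carbon C3a shifts to the new carbon as N2 leaves (forming C4–C4a); the closest known reaction type is the Lewis acid-promoted silyldiazomethane homologation of benzo-fused cyclic ketones such as 1-indanones and 1-tetralones, a Tiffeneau–Demjanov-type enlargement not yet shown on a 2-arylbenzofuran-3(2H)-one. The pyranone is not made by a cyclisation: it arises from the furanone by a 1,2-shift that inserts one carbon (five- to six-membered ring expansion). No stereocentre is fixed, since C2 stays racemic and enolisable, which step 7 exploits. The step needs C3a to migrate and not C2 (which would give the flavan-4-one); this is secured because C3a lies ortho, ortho and para to the oxygens on C4, C7a and C6 and can bridge like a phenonium ion, whereas C2 is hindered and inductively deactivated by O1. It also needs attack at the carbonyl carbon and not O-alkylation of the 3-hydroxybenzofuran tautomer, for which the aprotic medium, the Lewis acid and the bulky silyl diazoalkane are chosen. A second insertion is blocked because the product stays masked as the α-silyl ketone (or its silyl enol ether) until the acidic work-up removes silicon and leaves the C4 methylene.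

**Step 7**
Reactants: 13 racemic 5,7-bis(benzyloxy)-2-[3,4-bis(benzyloxy)phenyl]chroman-3-one
Product: 14 (2R,3R)-5,7-bis(benzyloxy)-2-[3,4-bis(benzyloxy)phenyl]chroman-3-ol (tetra-O-benzyl-(−)-epicatechin)
Conditions: trans-RuCl2[(S)-BINAP][(R,R)-DPEN] (1 mol%), t-BuOK (10 mol%), H2 (10 atm), i-PrOH/toluene, 25 °C, O2 excluded
Reagents that add atoms: none
Why: Noyori asymmetric hydrogenation under dynamic kinetic resolution, as established for 2-aryl- and 2-alkoxycycloalkanones, should set both centres at once: the base keeps the C2 epimers in equilibrium through the enolate, the chiral Ru–H/N–H catalyst reduces the 2R ketone preferentially, and hydride reaches C3 on the face away from the 2-aryl group, giving the cis (2R,3R) alcohol.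

**Step 8**
Reactants: 15 syringic acid; 2 benzyl bromide
Product: 17 4-(benzyloxy)-3,5-dimethoxybenzoic acid, via benzyl 4-(benzyloxy)-3,5-dimethoxybenzoate 16 (not isolated)
Conditions: BnBr (2.2 equiv), K2CO3, DMF, 60 °C; then 2 M NaOH, MeOH, 65 °C; then HCl
Reagents that add atoms: benzyl bromide (2), BrCc1ccccc1; sodium hydroxide, [Na+].[OH-]
Why: Williamson O-benzylation of the phenol (with concurrent benzyl ester formation) followed by saponification should give the acid, since hydroxide cleaves the ester while the aryl benzyl ether stays.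

**Step 9**
Reactants: 14 (2R,3R)-5,7-bis(benzyloxy)-2-[3,4-bis(benzyloxy)phenyl]chroman-3-ol; 17 4-(benzyloxy)-3,5-dimethoxybenzoic acid
Product: 18 (2R,3R)-5,7-bis(benzyloxy)-2-[3,4-bis(benzyloxy)phenyl]chroman-3-yl 4-(benzyloxy)-3,5-dimethoxybenzoate
Conditions: DCC, DMAP (cat.), CH2Cl2, 0 °C → rt
Reagents that add atoms: none
Why: Steglich esterification, with DCC activating the acid and DMAP transferring the acyl group to the hindered axial 3-hydroxyl as in the acylation of benzylated epicatechin with benzylated gallic acid, breaks no bond at C2 or C3, so both centres are retained.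

**Step 10**
Reactants: 18 (2R,3R)-5,7-bis(benzyloxy)-2-[3,4-bis(benzyloxy)phenyl]chroman-3-yl 4-(benzyloxy)-3,5-dimethoxybenzoate
Product: 19 (2R,3R)-2-(3,4-dihydroxyphenyl)-5,7-dihydroxychroman-3-yl 4-hydroxy-3,5-dimethoxybenzoate (target)
Conditions: H2 (1 atm), 20% Pd(OH)2/C, THF/MeOH, rt
Reagents that add atoms: none
Why: Catalytic hydrogenolysis of the five aryl benzyl ethers over Pearlman's catalyst at atmospheric pressure should release the target, because the benzoate ester, the methyl ethers and the cyclic benzylic ether O1–C2 persist under these conditions and neither stereocentre is touched.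

**Compound list**

1 | 3,4-dihydroxyphenylacetic acid | OC(=O)Cc1ccc(O)c(O)c1 | starting material
2 | benzyl bromide | BrCc1ccccc1 | starting material
3 | benzyl 2-[3,4-bis(benzyloxy)phenyl]acetate | O=C(Cc1ccc(OCc2ccccc2)c(OCc2ccccc2)c1)OCc1ccccc1 | intermediate
4 | 4-acetamidobenzenesulfonyl azide | CC(=O)Nc1ccc(cc1)S(=O)(=O)N=[N+]=[N-] | starting material
5 | benzyl 2-[3,4-bis(benzyloxy)phenyl]-2-diazoacetate | [N-]=[N+]=C(C(=O)OCc1ccccc1)c1ccc(OCc2ccccc2)c(OCc2ccccc2)c1 | intermediate
6 | 3,5-bis(benzyloxy)phenol | Oc1cc(OCc2ccccc2)cc(OCc2ccccc2)c1 | starting material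
7 | benzyl 2-[3,5-bis(benzyloxy)phenoxy]-2-[3,4-bis(benzyloxy)phenyl]acetate (racemic) | O=C(OCc1ccccc1)C(Oc1cc(OCc2ccccc2)cc(OCc2ccccc2)c1)c1ccc(OCc2ccccc2)c(OCc2ccccc2)c1 | intermediate
8 | 2-[3,5-bis(benzyloxy)phenoxy]-2-[3,4-bis(benzyloxy)phenyl]acetic acid (racemic) | OC(=O)C(Oc1cc(OCc2ccccc2)cc(OCc2ccccc2)c1)c1ccc(OCc2ccccc2)c(OCc2ccccc2)c1 | intermediate
9 | 2-[3,5-bis(benzyloxy)phenoxy]-2-[3,4-bis(benzyloxy)phenyl]acetic trifluoroacetic anhydride (racemic, not isolated) | O=C(OC(=O)C(F)(F)F)C(Oc1cc(OCc2ccccc2)cc(OCc2ccccc2)c1)c1ccc(OCc2ccccc2)c(OCc2ccccc2)c1 | intermediate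
10 | 4,6-bis(benzyloxy)-2-[3,4-bis(benzyloxy)phenyl]benzofuran-3(2H)-one (racemic, C2 labile) | O=C1c2c(OCc3ccccc3)cc(OCc3ccccc3)cc2OC1c1ccc(OCc2ccccc2)c(OCc2ccccc2)c1 | intermediate
11 | trimethylsilyldiazomethane | C[Si](C)(C)C=[N+]=[N-] | starting material
12 | 5,7-bis(benzyloxy)-2-[3,4-bis(benzyloxy)phenyl]-4-(trimethylsilyl)chroman-3-one (racemic diastereomer mixture, not isolated) | O=C1C([Si](C)(C)C)c2c(OCc3ccccc3)cc(OCc3ccccc3)cc2OC1c1ccc(OCc2ccccc2)c(OCc2ccccc2)c1 | intermediate
13 | 5,7-bis(benzyloxy)-2-[3,4-bis(benzyloxy)phenyl]chroman-3-one (racemic, C2 labile; tetra-O-benzylflavan-3-one) | O=C1Cc2c(OCc3ccccc3)cc(OCc3ccccc3)cc2OC1c1ccc(OCc2ccccc2)c(OCc2ccccc2)c1 | intermediate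
14 | (2R,3R)-5,7-bis(benzyloxy)-2-[3,4-bis(benzyloxy)phenyl]chroman-3-ol | O[C@@H]1Cc2c(OCc3ccccc3)cc(OCc3ccccc3)cc2O[C@@H]1c1ccc(OCc2ccccc2)c(OCc2ccccc2)c1 | intermediate
15 | syringic acid (4-hydroxy-3,5-dimethoxybenzoic acid) | COc1cc(C(=O)O)cc(OC)c1O | starting material
16 | benzyl 4-(benzyloxy)-3,5-dimethoxybenzoate (not isolated) | COc1cc(C(=O)OCc2ccccc2)cc(OC)c1OCc1ccccc1 | intermediate
17 | 4-(benzyloxy)-3,5-dimethoxybenzoic acid | COc1cc(C(=O)O)cc(OC)c1OCc1ccccc1 | intermediate
18 | (2R,3R)-5,7-bis(benzyloxy)-2-[3,4-bis(benzyloxy)phenyl]chroman-3-yl 4-(benzyloxy)-3,5-dimethoxybenzoate | COc1cc(C(=O)O[C@@H]2Cc3c(OCc4ccccc4)cc(OCc4ccccc4)cc3O[C@@H]2c2ccc(OCc3ccccc3)c(OCc3ccccc3)c2)cc(OC)c1OCc1ccccc1 | intermediate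
19 | (2R,3R)-2-(3,4-dihydroxyphenyl)-5,7-dihydroxychroman-3-yl 4-hydroxy-3,5-dimethoxybenzoate | COc1cc(C(=O)O[C@@H]2Cc3c(O)cc(O)cc3O[C@@H]2c2ccc(O)c(O)c2)cc(OC)c1O | target

**Step count**

Total steps: 10. Longest linear sequence: 9 steps (1 → 3 → 5 → 7 → 8 → 10 → 13 → 14 → 18 → 19); step 8 is a one-step side branch.

**Steps most likely to fail**

Step 6 (carries the label). The diazoalkane may add too slowly to a carbonyl that three oxygen donors deactivate. The 3-hydroxybenzofuran tautomer may be alkylated or silylated on oxygen. C2 may shift in place of C3a and lead to the 4-ketone. A stoichiometric, stronger Lewis acid would be tried first. The fallback uses known chemistry, leaves the route at acid 8 and avoids the ring expansion. Oxalyl chloride with catalytic DMF in CH2Cl2 should convert 8 into 2-[3,5-bis(benzyloxy)phenoxy]-2-[3,4-bis(benzyloxy)phenyl]acetyl chloride F1. Trimethylsilyldiazomethane (11) in THF/MeCN at 0 °C should acylate to 3-[3,5-bis(benzyloxy)phenoxy]-3-[3,4-bis(benzyloxy)phenyl]-1-diazopropan-2-one F2. Rh2(OAc)4 in CH2Cl2 should then close C4–C4a by intramolecular aromatic substitution of the rhodium carbenoid on the phloroglucinol ring, the established way from aryloxy diazoketones to chroman-3-ones. The route is rejoined at 13.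

Step 7. Racemisation at C2 may not keep pace with hydrogenation, or the catalyst may distinguish the enantiomers and faces poorly on a ketone with no aryl group directly on the carbonyl, so enantiomeric purity or cis selectivity may fall short. The enolate may also be lost to oxidation. The fallback sets out from 13 and replaces catalyst control by substrate control plus resolution. L-Selectride in THF at −78 °C should deliver hydride anti to the 2-aryl group and give the racemic cis alcohol, that is 14 together with its mirror image (2S,3S)-5,7-bis(benzyloxy)-2-[3,4-bis(benzyloxy)phenyl]chroman-3-ol F3. Preparative chromatography on a chiral stationary phase separates the two, and F3 is returned to 13 by Dess–Martin oxidation for another pass. The route is rejoined at 14.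

Step 5. The activated acid may lose carbon monoxide, because the α-aryloxybenzyl cation left behind is well stabilised. Acid may transfer benzyl groups on the phloroglucinol ring. The enolisable product may autoxidise at C2 during work-up. The fallback sets out from 8 and acylates the ring through an iminium ion that cannot lose CO. Carbodiimide coupling with dimethylamine (EDC, HOBt, CH2Cl2) should give 2-[3,5-bis(benzyloxy)phenoxy]-2-[3,4-bis(benzyloxy)phenyl]-N,N-dimethylacetamide F4. POCl3 in refluxing CH2Cl2 should effect a Vilsmeier–Haack-type cyclisation of the chloroiminium ion onto the ring, giving 4,6-bis(benzyloxy)-2-[3,4-bis(benzyloxy)phenyl]-N,N-dimethylbenzofuran-3-amine F5 after loss of HCl. Mild aqueous acid (dilute HCl, THF, rt, under argon) should hydrolyse this enamine. The route is rejoined at 10.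

**Further compounds**

F1 | step 6 | 2-[3,5-bis(benzyloxy)phenoxy]-2-[3,4-bis(benzyloxy)phenyl]acetyl chloride (racemic) | ClC(=O)C(Oc1cc(OCc2ccccc2)cc(OCc2ccccc2)c1)c1ccc(OCc2ccccc2)c(OCc2ccccc2)c1
F2 | step 6 | 3-[3,5-bis(benzyloxy)phenoxy]-3-[3,4-bis(benzyloxy)phenyl]-1-diazopropan-2-one (racemic) | [N-]=[N+]=CC(=O)C(Oc1cc(OCc2ccccc2)cc(OCc2ccccc2)c1)c1ccc(OCc2ccccc2)c(OCc2ccccc2)c1
F3 | step 7 | (2S,3S)-5,7-bis(benzyloxy)-2-[3,4-bis(benzyloxy)phenyl]chroman-3-ol (mirror image of 14) | O[C@H]1Cc2c(OCc3ccccc3)cc(OCc3ccccc3)cc2O[C@H]1c1ccc(OCc2ccccc2)c(OCc2ccccc2)c1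
F4 | step 5 | 2-[3,5-bis(benzyloxy)phenoxy]-2-[3,4-bis(benzyloxy)phenyl]-N,N-dimethylacetamide (racemic) | CN(C)C(=O)C(Oc1cc(OCc2ccccc2)cc(OCc2ccccc2)c1)c1ccc(OCc2ccccc2)c(OCc2ccccc2)c1
F5 | step 5 | 4,6-bis(benzyloxy)-2-[3,4-bis(benzyloxy)phenyl]-N,N-dimethylbenzofuran-3-amine | CN(C)c1c(-c2ccc(OCc3ccccc3)c(OCc3ccccc3)c2)oc2cc(OCc3ccccc3)cc(OCc3ccccc3)c12
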